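**Plan**

Labels: ring B is the central benzene (a1 bears Cb, a2 bears Cf, a3 and a5 bear the furan oxygens, a4 is CH, a6 bears C3F); ring D is the resorcinol ring on Cf (d1 on Cf, d6 on Ca); rings E (O–C2E–Cf) and F (O–C2F–C3F) are the dihydrofurans; ring C is the carbocycle a1–a2–Cf–d1–d6–Ca–Cb; PMB = 4-methoxybenzyl, TIPS = triisopropylsilyl.
Cuts, in retrosynthetic order: the seven O–CH3 bonds; the Ca–aryl bond (anisole onto a Ca cation); the Ca–Cb bond of ring C, through the Ca=Cb alkene and SO2 extrusion from an eight-membered Ca–SO2–Cb sulfone; the two C–S bonds; C2F–C3F and C2E–Cf (carbene C–H insertions); a6–C3F, a2–Cf and the d6–Ca carbon (aryllithium chemistry).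
Enabling feature: Ca and Cb are the only adjacent sp3 carbons of ring C and both are benzylic (Ca on d6 of ring D, Cb on a1 of ring B), so their bond can be the alkene left when a bis-benzylic thiocine S,S-dioxide loses SO2 (Ramberg–Bäcklund); the poorly nucleophilic a1 never has to close a ring.
Forward: ring B (3,5-dihydroxybenzyl alcohol) is PMB-protected and dibrominated; ring E, then ring F, are each made by Br/Li exchange, acylation, hydrazone formation and Rh-carbene insertion into the adjacent PMB ether; the d6 and a1 hydroxymethyl groups are joined through sulfur, the sulfide is oxidised, the sulfone is contracted to ring C, anisole is added to Ca and the methyl ethers are cleaved.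
Stereochemistry: Cf and C3F come from the two insertions, run with antipodal Rh2(PTAD)4 catalysts; C2E and C2F are then equilibrated to trans by reversible acid ionisation; Ca is set last by substrate control, the aryl group entering the Ca cation on the convex face of the folded ring C. Hydrogen added to a Ca-aryl alkene would be expected to enter on that same face and give the Ca epimer, which is why the aryl group is introduced after the contraction.

Key step: step 16

Assumption: Rh2(S-PTAD)4, dirhodium tetrakis[(S)-(1-adamantyl)(phthalimido)acetate], is taken to give the 3S centre (Cf) in step 6 and its antipode Rh2(R-PTAD)4 the mirror-image centre (C3F) in step 10; should the first insertion show the opposite sense, the two catalysts change places.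

**Route**

Step 1
Reactants: 1 3,5-dihydroxybenzyl alcohol; 2 4-methoxybenzyl chloride (2.1 equiv)
Product: 3 [3,5-bis(4-methoxybenzyloxy)phenyl]methanol
Conditions: K2CO3, DMF, 60 °C
Reagents that add atoms: none
Why: Williamson etherification in which K2CO3 deprotonates only the phenols, so both are benzylated while the benzylic alcohol stays free; the PMB methylene groups later become C2E and C2F with their 4-methoxyphenyl groups.

Step 2
Reactants: 3 [3,5-bis(4-methoxybenzyloxy)phenyl]methanol
Product: 4 [2,6-dibromo-3,5-bis(4-methoxybenzyloxy)phenyl]methanol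
Conditions: NBS (2.05 equiv), MeCN, 0 °C, dark
Reagents that add atoms: N-bromosuccinimide O=C1CCC(=O)N1Br
Why: Electrophilic aromatic bromination in which the two ring B carbons para to one alkoxy group and ortho to the other (a2, a6) react in turn, the doubly flanked a4 and the anisole-type PMB rings being much slower.

Step 3
Reactants: 4 [2,6-dibromo-3,5-bis(4-methoxybenzyloxy)phenyl]methanol
Product: 5 {[2,6-dibromo-3,5-bis(4-methoxybenzyloxy)benzyl]oxy}triisopropylsilane
Conditions: TIPSCl, imidazole, DMF, rt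
Reagents that add atoms: chlorotriisopropylsilane CC(C)[Si](Cl)(C(C)C)C(C)C
Why: Silylation of the primary alcohol; the bulky TIPS group is chosen because it resists 1,4-migration from oxygen to an adjacent aryllithium and its hindered, weakly basic oxygen should not intercept the later rhodium carbenes as an oxonium ylide.

Step 4
Reactants: 5 {[2,6-dibromo-3,5-bis(4-methoxybenzyloxy)benzyl]oxy}triisopropylsilane; 6 3,5-dimethoxybenzonitrile
Product: 8 1-[3-bromo-4,6-bis(4-methoxybenzyloxy)-2-(triisopropylsilyloxymethyl)phenyl]-1-(3,5-dimethoxyphenyl)methanimine (N–H ketimine), via aryllithium 7 (not isolated)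
Conditions: n-BuLi (1.0 equiv), THF, −78 °C; then 6, −78 to 0 °C; MeOH
Reagents that add atoms: none
Why: Bromine–lithium exchange of one of the two equivalent bromides followed by addition of the aryllithium to the nitrile forms the a2–Cf bond; the N-lithio ketimine cannot react further and the hindered N–H ketimine should survive isolation.

Step 5
Reactants: 8 N–H ketimine
Product: 9 hydrazone of [3-bromo-4,6-bis(4-methoxybenzyloxy)-2-(triisopropylsilyloxymethyl)phenyl](3,5-dimethoxyphenyl)methanone
Conditions: N2H4·H2O (5 equiv), AcOH (cat.), EtOH, 60 °C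
Reagents that add atoms: hydrazine NN
Why: Transimination, in which hydrazine exchanges with the N–H ketimine with loss of ammonia far more readily than it would condense with the corresponding di-ortho-substituted benzophenone.

Step 6
Reactants: 9 hydrazone
Product: 11 (2R,3S)-5-bromo-3-(3,5-dimethoxyphenyl)-6-(4-methoxybenzyloxy)-2-(4-methoxyphenyl)-4-(triisopropylsilyloxymethyl)-2,3-dihydrobenzofuran (ring E closed; 2,3-cis), via diazo compound 10 (not isolated)
Conditions: MnO2, CH2Cl2, 0 °C; filtration; Rh2(S-PTAD)4 (1 mol %), CH2Cl2, 0 °C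
Reagents that add atoms: none
Why: Dehydrogenation of the hydrazone gives the diaryldiazomethane, and the derived donor/donor rhodium carbene undergoes intramolecular 1,5 C–H insertion into the benzylic, oxygen-activated methylene of the ortho PMB ether, forming C2E–Cf; the chiral carboxylate ligands set Cf (3S) by face selection at the carbene carbon, and the cis relation at C2E follows from the tight hydride-shift and ring-closure sequence.

Step 7
Reactants: 11 ring E bromide; 12 3,5-dimethoxybenzoyl chloride (1.5 equiv)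
Product: 14 [(2R,3S)-3-(3,5-dimethoxyphenyl)-6-(4-methoxybenzyloxy)-2-(4-methoxyphenyl)-4-(triisopropylsilyloxymethyl)-2,3-dihydrobenzofuran-5-yl](3,5-dimethoxyphenyl)methanone, via aryllithium 13 (not isolated)
Conditions: n-BuLi (1.05 equiv), THF, −78 °C; then cannulation into 12, THF, −78 °C
Reagents that add atoms: none
Why: Bromine–lithium exchange at a6 and acylation by inverse addition form the a6–C3F bond; the di-ortho-substituted ketone is too hindered to add a second aryllithium, and the ketone level is wanted because it deactivates the new dimethoxyphenyl ring for step 8.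

Step 8
Reactants: 14 ketone
Product: 15 [(2R,3R)-3-(2-bromo-3,5-dimethoxyphenyl)-6-(4-methoxybenzyloxy)-2-(4-methoxyphenyl)-4-(triisopropylsilyloxymethyl)-2,3-dihydrobenzofuran-5-yl](3,5-dimethoxyphenyl)methanone (geometry unchanged; the C3 descriptor changes only through the rank of bromine)
Conditions: NBS (1.0 equiv), MeCN/CH2Cl2, −20 °C, dark
Reagents that add atoms: N-bromosuccinimide O=C1CCC(=O)N1Br
Why: Electrophilic aromatic bromination in which ring D is the only 1,3-dimethoxyarene not conjugated to a carbonyl and reacts at d6 (equivalent to d2), para to one methoxy group, while the ketone-bound dimethoxyphenyl ring is deactivated and the acylated ring B offers only the doubly flanked a4.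

Step 9
Reactants: 15 bromo ketone
Product: 16 hydrazone of 15
Conditions: N2H4·H2O (30 equiv), AcOH (cat.), EtOH, 100 °C, sealed tube
Reagents that add atoms: hydrazine NN
Why: Hydrazone formation by condensation, run under forcing conditions because the carbonyl is flanked by the a1 and a5 substituents; aryl bromide, silyl ether and PMB ether are inert to hydrazine.

Step 10
Reactants: 16 hydrazone
Product: 18 (2R,3R,5R,6S)-3-(2-bromo-3,5-dimethoxyphenyl)-5-(3,5-dimethoxyphenyl)-2,6-bis(4-methoxyphenyl)-4-(triisopropylsilyloxymethyl)-2,3,5,6-tetrahydrobenzo[1,2-b:5,4-b']difuran (rings E and F both cis), via diazo compound 17 (not isolated)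
Conditions: MnO2, CH2Cl2, 0 °C; filtration; Rh2(R-PTAD)4 (1 mol %), CH2Cl2, 0 °C
Reagents that add atoms: none
Why: The same hydrazone dehydrogenation and rhodium-carbene 1,5 C–H insertion, now into the remaining PMB ether, forms C2F–C3F and closes ring F cis; the antipodal catalyst reverses the face selection so that C3F is set R (both C3 aryl groups on the same face of ring B) under catalyst control, the ring E stereocentres lying remote on the other side of ring B.

Step 11
Reactants: 18 cis,cis compound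
Product: 19 (2S,3R,5R,6R)-3-(2-bromo-3,5-dimethoxyphenyl)-5-(3,5-dimethoxyphenyl)-2,6-bis(4-methoxyphenyl)-4-(triisopropylsilyloxymethyl)-2,3,5,6-tetrahydrobenzo[1,2-b:5,4-b']difuran (rings E and F both trans)
Conditions: TFA (10 equiv), CH2Cl2, 0 °C to rt
Reagents that add atoms: none
Why: Acid-mediated epimerisation, in which TFA reversibly ionises each C2–O bond to a 4-methoxybenzyl cation beside the free phenol (the ionisation that cleaves PMB aryl ethers) and reclosure under thermodynamic control gives the trans-2,3-diaryl arrangement by inverting only C2E and C2F, Cf and C3F being untouched.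

Step 12
Reactants: 19 trans,trans bromide
Product: 22 {2-[(2S,3S,5R,6R)-5-(3,5-dimethoxyphenyl)-2,6-bis(4-methoxyphenyl)-4-(triisopropylsilyloxymethyl)-2,3,5,6-tetrahydrobenzo[1,2-b:5,4-b']difuran-3-yl]-4,6-dimethoxyphenyl}methanol, via aryllithium 20 (not isolated), via aldehyde 21 (not isolated)
Conditions: n-BuLi (1.1 equiv), THF, −78 °C; DMF, −78 to 0 °C; then MeOH, NaBH4, 0 °C
Reagents that add atoms: N,N-dimethylformamide CN(C)C=O
Why: Bromine–lithium exchange, formylation of the aryllithium with DMF and borohydride reduction of the aldehyde in the same flask install the Ca carbon on d6 as a hydroxymethyl group.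

Step 13
Reactants: 22 silyl ether alcohol
Product: 23 {(2S,3S,5R,6R)-3-[2-(hydroxymethyl)-3,5-dimethoxyphenyl]-5-(3,5-dimethoxyphenyl)-2,6-bis(4-methoxyphenyl)-2,3,5,6-tetrahydrobenzo[1,2-b:5,4-b']difuran-4-yl}methanol (diol)
Conditions: TBAF, THF, 0 °C to rt
Reagents that add atoms: none
Why: Fluoride-induced desilylation frees the Cb alcohol on a1.

Step 14
Reactants: 23 diol
Product: 25 thiocine (eight-membered cyclic sulfide; ring atoms S, Cb, a1, a2, Cf, d1, d6, Ca; Ca and Cb both CH2; C2E S, Cf S, C2F R, C3F R), via dibromide 24 (not isolated)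
Conditions: PBr3, CH2Cl2, −20 °C, cold NaHCO3 wash; then slow addition to Na2S·9H2O, DMF, rt (about 2 mM)
Reagents that add atoms: sodium sulfide [Na+].[Na+].[S-2]
Why: Both benzylic alcohols are converted into bromides (the electron-rich ring D bromide is too labile to store) and double nucleophilic substitution by sulfide at high dilution, first intermolecular SN2 and then ring closure by the thiolate, gives the thiocine in the way cyclic bis-benzylic sulfides are usually made from bis(bromomethyl)arenes.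

Step 15
Reactants: 25 thiocine
Product: 27 thiocine S,S-dioxide (eight-membered sulfone Cb–SO2–Ca; stereocentres as in 25), via sulfoxide 26 (not isolated)
Conditions: mCPBA (2.2 equiv), CH2Cl2, 0 °C to rt
Reagents that add atoms: 3-chloroperoxybenzoic acid OOC(=O)c1cccc(Cl)c1
Why: Peracid oxidation at sulfur through the sulfoxide to the sulfone; the methoxyarenes are inert at this temperature and no alkene is present yet.

Step 16
Reactants: 27 thiocine S,S-dioxide
Product: 30 ring C alkene (Ca(H)=Cb(H), cis within the seven-membered ring; hexamethyl ether; C2E S, Cf S, C2F R, C3F R), via bromosulfone 28 (not isolated), via episulfone 29 (not isolated)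
Conditions: KOH/Al2O3, CBr2F2, t-BuOH/CH2Cl2, 0 °C to rt
Reagents that add atoms: none
Why: Hydroxide on alumina deprotonates a sulfone α-carbon (Ca or Cb), the carbanion is brominated by CBr2F2 to give the α-bromosulfone, deprotonation at the other α-carbon is followed by intramolecular displacement of bromide to give the episulfone, and cheletropic loss of SO2 leaves the Ca=Cb double bond. This is the Ramberg–Bäcklund reaction with in situ halogenation, as established for acyclic and cyclic bis-benzylic sulfones (stilbenes, cyclophane dienes, benzo-fused cycloalkenes). The only ring closed by bond formation is the three-membered episulfone (3-exo-tet); ring C arises by contraction of the eight-membered thiocine to the seven-membered carbocycle when sulfur is extruded, so the alkene is necessarily cis. No stereocentre is created, and because both α-carbons are methylene groups either order of halogenation and closure converges on the same alkene. The step needs carbanion chemistry to stay at Ca and Cb and away from the diarylmethine protons at Cf and C3F, whose deprotonation would open rings E and F by β-elimination of phenoxide; the far higher acidity of the sulfone α-protons secures this.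

Step 17
Reactants: 30 ring C alkene; 31 anisole (co-solvent, large excess)
Product: 32 heptamethyl ether of the target (Ca S, Cf S, C2E S, C2F R, C3F R)
Conditions: TfOH (10 mol %), anisole/CH2Cl2 (1:4), −20 to 0 °C
Reagents that add atoms: none
Why: Acid-catalysed Friedel–Crafts hydroarylation of a styrene-type alkene, in which protonation at Cb gives the Ca cation stabilised by the ortho and para methoxy groups of ring D (a Cb cation on ring B would have only meta oxygens) and anisole attacks through its para carbon on the convex face of the folded dibenzocycloheptene, the face carrying Cf–H and C3F–H, since the concave face is closed by the ring B/ring D fold and the C3F aryl group; the new aryl is therefore cis to Cf–H and Ca is S.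

Step 18
Reactants: 32 heptamethyl ether
Product: 33 CNP0136963.1 (target; Ca S, Cf S, C2E S, C2F R, C3F R)
Conditions: BBr3 (excess), CH2Cl2, −78 °C to rt; then MeOH/H2O
Reagents that add atoms: none
Why: Lewis acid cleavage of the seven aryl methyl ethers (bromide attacks the O-methyl group of each boron-complexed ether) and hydrolysis of the aryl borates; rings E and F are already in their thermodynamic trans form, so any reversible C2–O ionisation returns the same isomers.

**Compound list**

1 | 3,5-dihydroxybenzyl alcohol | OCc1cc(O)cc(O)c1 | starting material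
2 | 4-methoxybenzyl chloride | COc1ccc(CCl)cc1 | starting material
3 | [3,5-bis(4-methoxybenzyloxy)phenyl]methanol | OCc1cc(OCc2ccc(OC)cc2)cc(OCc2ccc(OC)cc2)c1 | intermediate
4 | [2,6-dibromo-3,5-bis(4-methoxybenzyloxy)phenyl]methanol | OCc1c(Br)c(OCc2ccc(OC)cc2)cc(OCc2ccc(OC)cc2)c1Br | intermediate
5 | {[2,6-dibromo-3,5-bis(4-methoxybenzyloxy)benzyl]oxy}triisopropylsilane | CC(C)[Si](C(C)C)(C(C)C)OCc1c(Br)c(OCc2ccc(OC)cc2)cc(OCc2ccc(OC)cc2)c1Br | intermediate
6 | 3,5-dimethoxybenzonitrile | COc1cc(OC)cc(C#N)c1 | starting material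
7 | [3-bromo-4,6-bis(4-methoxybenzyloxy)-2-(triisopropylsilyloxymethyl)phenyl]lithium | CC(C)[Si](C(C)C)(C(C)C)OCc1c(Br)c(OCc2ccc(OC)cc2)cc(OCc2ccc(OC)cc2)c1[Li] | intermediate (not isolated)
8 | 1-[3-bromo-4,6-bis(4-methoxybenzyloxy)-2-(triisopropylsilyloxymethyl)phenyl]-1-(3,5-dimethoxyphenyl)methanimine | CC(C)[Si](C(C)C)(C(C)C)OCc1c(Br)c(OCc2ccc(OC)cc2)cc(OCc2ccc(OC)cc2)c1C(=N)c1cc(OC)cc(OC)c1 | intermediate
9 | hydrazone of [3-bromo-4,6-bis(4-methoxybenzyloxy)-2-(triisopropylsilyloxymethyl)phenyl](3,5-dimethoxyphenyl)methanone | CC(C)[Si](C(C)C)(C(C)C)OCc1c(Br)c(OCc2ccc(OC)cc2)cc(OCc2ccc(OC)cc2)c1C(=NN)c1cc(OC)cc(OC)c1 | intermediate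
10 | [3-bromo-4,6-bis(4-methoxybenzyloxy)-2-(triisopropylsilyloxymethyl)phenyl](3,5-dimethoxyphenyl)diazomethane | CC(C)[Si](C(C)C)(C(C)C)OCc1c(Br)c(OCc2ccc(OC)cc2)cc(OCc2ccc(OC)cc2)c1C(=[N+]=[N-])c1cc(OC)cc(OC)c1 | intermediate (not isolated)
11 | (2R,3S)-5-bromo-3-(3,5-dimethoxyphenyl)-6-(4-methoxybenzyloxy)-2-(4-methoxyphenyl)-4-(triisopropylsilyloxymethyl)-2,3-dihydrobenzofuran (2,3-cis) | CC(C)[Si](C(C)C)(C(C)C)OCc1c2c(cc(OCc3ccc(OC)cc3)c1Br)O[C@@H](c1ccc(OC)cc1)[C@H]2c1cc(OC)cc(OC)c1 | intermediate
12 | 3,5-dimethoxybenzoyl chloride | COc1cc(OC)cc(C(=O)Cl)c1 | starting material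
13 | 5-lithio analogue of 11 (lithium in place of bromine at a6) | CC(C)[Si](C(C)C)(C(C)C)OCc1c2c(cc(OCc3ccc(OC)cc3)c1[Li])O[C@@H](c1ccc(OC)cc1)[C@H]2c1cc(OC)cc(OC)c1 | intermediate (not isolated)
14 | [(2R,3S)-3-(3,5-dimethoxyphenyl)-6-(4-methoxybenzyloxy)-2-(4-methoxyphenyl)-4-(triisopropylsilyloxymethyl)-2,3-dihydrobenzofuran-5-yl](3,5-dimethoxyphenyl)methanone | CC(C)[Si](C(C)C)(C(C)C)OCc1c2c(cc(OCc3ccc(OC)cc3)c1C(=O)c1cc(OC)cc(OC)c1)O[C@@H](c1ccc(OC)cc1)[C@H]2c1cc(OC)cc(OC)c1 | intermediate
15 | [(2R,3R)-3-(2-bromo-3,5-dimethoxyphenyl)-6-(4-methoxybenzyloxy)-2-(4-methoxyphenyl)-4-(triisopropylsilyloxymethyl)-2,3-dihydrobenzofuran-5-yl](3,5-dimethoxyphenyl)methanone (2,3-cis) | CC(C)[Si](C(C)C)(C(C)C)OCc1c2c(cc(OCc3ccc(OC)cc3)c1C(=O)c1cc(OC)cc(OC)c1)O[C@@H](c1ccc(OC)cc1)[C@H]2c1cc(OC)cc(OC)c1Br | intermediate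
16 | hydrazone of 15 | CC(C)[Si](C(C)C)(C(C)C)OCc1c2c(cc(OCc3ccc(OC)cc3)c1C(=NN)c1cc(OC)cc(OC)c1)O[C@@H](c1ccc(OC)cc1)[C@H]2c1cc(OC)cc(OC)c1Br | intermediate
17 | diazo compound from 16 (C=N2 in place of C=O of 15) | CC(C)[Si](C(C)C)(C(C)C)OCc1c2c(cc(OCc3ccc(OC)cc3)c1C(=[N+]=[N-])c1cc(OC)cc(OC)c1)O[C@@H](c1ccc(OC)cc1)[C@H]2c1cc(OC)cc(OC)c1Br | intermediate (not isolated)
18 | (2R,3R,5R,6S)-3-(2-bromo-3,5-dimethoxyphenyl)-5-(3,5-dimethoxyphenyl)-2,6-bis(4-methoxyphenyl)-4-(triisopropylsilyloxymethyl)-2,3,5,6-tetrahydrobenzo[1,2-b:5,4-b']difuran (both rings cis) | CC(C)[Si](C(C)C)(C(C)C)OCc1c2c(cc3c1[C@@H](c1cc(OC)cc(OC)c1)[C@@H](c1ccc(OC)cc1)O3)O[C@@H](c1ccc(OC)cc1)[C@H]2c1cc(OC)cc(OC)c1Br | intermediate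
19 | (2S,3R,5R,6R)-3-(2-bromo-3,5-dimethoxyphenyl)-5-(3,5-dimethoxyphenyl)-2,6-bis(4-methoxyphenyl)-4-(triisopropylsilyloxymethyl)-2,3,5,6-tetrahydrobenzo[1,2-b:5,4-b']difuran (both rings trans) | CC(C)[Si](C(C)C)(C(C)C)OCc1c2c(cc3c1[C@@H](c1cc(OC)cc(OC)c1)[C@H](c1ccc(OC)cc1)O3)O[C@H](c1ccc(OC)cc1)[C@H]2c1cc(OC)cc(OC)c1Br | intermediate
20 | d6-lithio analogue of 19 (lithium in place of bromine on ring D) | CC(C)[Si](C(C)C)(C(C)C)OCc1c2c(cc3c1[C@@H](c1cc(OC)cc(OC)c1)[C@H](c1ccc(OC)cc1)O3)O[C@H](c1ccc(OC)cc1)[C@H]2c1cc(OC)cc(OC)c1[Li] | intermediate (not isolated)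
21 | 2-[(2S,3S,5R,6R)-5-(3,5-dimethoxyphenyl)-2,6-bis(4-methoxyphenyl)-4-(triisopropylsilyloxymethyl)-2,3,5,6-tetrahydrobenzo[1,2-b:5,4-b']difuran-3-yl]-4,6-dimethoxybenzaldehyde | CC(C)[Si](C(C)C)(C(C)C)OCc1c2c(cc3c1[C@@H](c1cc(OC)cc(OC)c1)[C@H](c1ccc(OC)cc1)O3)O[C@H](c1ccc(OC)cc1)[C@H]2c1cc(OC)cc(OC)c1C=O | intermediate (not isolated)
22 | {2-[(2S,3S,5R,6R)-5-(3,5-dimethoxyphenyl)-2,6-bis(4-methoxyphenyl)-4-(triisopropylsilyloxymethyl)-2,3,5,6-tetrahydrobenzo[1,2-b:5,4-b']difuran-3-yl]-4,6-dimethoxyphenyl}methanol | CC(C)[Si](C(C)C)(C(C)C)OCc1c2c(cc3c1[C@@H](c1cc(OC)cc(OC)c1)[C@H](c1ccc(OC)cc1)O3)O[C@H](c1ccc(OC)cc1)[C@H]2c1cc(OC)cc(OC)c1CO | intermediate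
23 | {(2S,3S,5R,6R)-3-[2-(hydroxymethyl)-3,5-dimethoxyphenyl]-5-(3,5-dimethoxyphenyl)-2,6-bis(4-methoxyphenyl)-2,3,5,6-tetrahydrobenzo[1,2-b:5,4-b']difuran-4-yl}methanol | OCc1c2c(cc3c1[C@@H](c1cc(OC)cc(OC)c1)[C@H](c1ccc(OC)cc1)O3)O[C@H](c1ccc(OC)cc1)[C@H]2c1cc(OC)cc(OC)c1CO | intermediate
24 | (2S,3S,5R,6R)-4-(bromomethyl)-3-[2-(bromomethyl)-3,5-dimethoxyphenyl]-5-(3,5-dimethoxyphenyl)-2,6-bis(4-methoxyphenyl)-2,3,5,6-tetrahydrobenzo[1,2-b:5,4-b']difuran | BrCc1c2c(cc3c1[C@@H](c1cc(OC)cc(OC)c1)[C@H](c1ccc(OC)cc1)O3)O[C@H](c1ccc(OC)cc1)[C@H]2c1cc(OC)cc(OC)c1CBr | intermediate (not isolated)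
25 | thiocine: cyclic sulfide Cb–S–Ca bridging a1 and d6 (C2E S, Cf S, C2F R, C3F R) | S1Cc2c3c(cc4c2[C@@H](c2cc(OC)cc(OC)c2)[C@H](c2ccc(OC)cc2)O4)O[C@H](c2ccc(OC)cc2)[C@H]3c2cc(OC)cc(OC)c2C1 | intermediate
26 | thiocine S-oxide (sulfoxide of 25; configuration at sulfur undefined) | O=S1Cc2c3c(cc4c2[C@@H](c2cc(OC)cc(OC)c2)[C@H](c2ccc(OC)cc2)O4)O[C@H](c2ccc(OC)cc2)[C@H]3c2cc(OC)cc(OC)c2C1 | intermediate (not isolated)
27 | thiocine S,S-dioxide (sulfone Cb–SO2–Ca; stereocentres as in 25) | O=S1(=O)Cc2c3c(cc4c2[C@@H](c2cc(OC)cc(OC)c2)[C@H](c2ccc(OC)cc2)O4)O[C@H](c2ccc(OC)cc2)[C@H]3c2cc(OC)cc(OC)c2C1 | intermediate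
28 | α-bromosulfone (drawn brominated at Cb; the Ca isomer is equivalent for the outcome; new centre undefined) | O=S1(=O)C(Br)c2c3c(cc4c2[C@@H](c2cc(OC)cc(OC)c2)[C@H](c2ccc(OC)cc2)O4)O[C@H](c2ccc(OC)cc2)[C@H]3c2cc(OC)cc(OC)c2C1 | intermediate (not isolated)
29 | episulfone (thiirane S,S-dioxide across Ca–Cb, fused to ring C; new centres undefined) | O=S1(=O)C2c3c4c(cc5c3[C@@H](c3cc(OC)cc(OC)c3)[C@H](c3ccc(OC)cc3)O5)O[C@H](c3ccc(OC)cc3)[C@H]4c3cc(OC)cc(OC)c3C12 | intermediate (not isolated)
30 | ring C alkene Ca(H)=Cb(H), hexamethyl ether (C2E S, Cf S, C2F R, C3F R) | C1=Cc2c3c(cc4c2[C@@H](c2cc(OC)cc(OC)c2)[C@H](c2ccc(OC)cc2)O4)O[C@H](c2ccc(OC)cc2)[C@H]3c2cc(OC)cc(OC)c21 | intermediate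
31 | anisole | COc1ccccc1 | starting material
32 | heptamethyl ether of the target (Ca S, Cf S, C2E S, C2F R, C3F R) | COc1ccc([C@@H]2Cc3c4c(cc5c3[C@@H](c3cc(OC)cc(OC)c3)[C@H](c3ccc(OC)cc3)O5)O[C@H](c3ccc(OC)cc3)[C@H]4c3cc(OC)cc(OC)c32)cc1 | intermediate
33 | CNP0136963.1 (Ca S, Cf S, C2E S, C2F R, C3F R) | Oc1ccc([C@@H]2Cc3c4c(cc5c3[C@@H](c3cc(O)cc(O)c3)[C@H](c3ccc(O)cc3)O5)O[C@H](c3ccc(O)cc3)[C@H]4c3cc(O)cc(O)c32)cc1 | target

**Step count and risks**

Total: 18 steps. Longest linear sequence: 18 steps (1 to 33); 2, 6, 12 and 31 enter as commercial reagents.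

Step 10 (second carbene insertion). What may go wrong: insufficient catalyst control at the hindered diaryl carbene, so that both faces are used and ring F forms as a diastereomer mixture, or diversion of the diazo compound into azine. Fallback, from ketone 15 back to 19: LiAlH4 reduces the ketone to benzhydrol F1. Sodium 4-methylbenzenesulfinate in TFA/CH2Cl2 then removes the PMB group, replaces the hydroxyl by the sulfonyl group and at the same time equilibrates ring E to trans, giving phenol sulfone F2. Cs2CO3 with (4-methoxybenzyl)dimethylsulfonium tetrafluoroborate in MeCN releases the ortho-quinone methide and the benzylic sulfur ylide, whose [4+1] annulation closes ring F directly trans. Because ring E is already a single enantiomer, the two ring F outcomes are diastereomers, 19 and the 5S,6S isomer F3, which are separated by chromatography; 19 continues with step 12.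

Step 14 (thiocine closure). What may go wrong: intermolecular thioether formation and self-alkylation of the very reactive ring D benzylic bromide outrun the eight-membered ring closure. Fallback, from diol 23 back to 25: thioacetic acid with catalytic ZnI2 substitutes only the ring D alcohol (SN1 through the 2,4-dimethoxybenzyl cation; the a1 alcohol cannot ionise) to give thioacetate alcohol F4. PBr3 converts the remaining alcohol into thioacetate bromide F5. K2CO3 in MeOH/THF at high dilution frees the thiolate, which closes the ring by intramolecular SN2 at the a1 bromomethyl group and gives 25.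

Step 17 (arylation at Ca). What may go wrong: oligomerisation of the alkene through the Ca cation, capture at the ortho carbon of anisole, or acid-induced opening of rings E and F with irreversible capture by anisole. Fallback, from alkene 30 back to 32: dry HCl in Et2O/CH2Cl2 at −40 °C adds in the Markovnikov sense to give the Ca chloride F6. This is used at once in a Negishi coupling with 4-MeOC6H4ZnCl, catalysed by NiCl2(dme) and 4,4'-di-tert-butyl-2,2'-bipyridine; the Ca radical is arylated on the same convex face, giving 32.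

Further compounds
F1 | step 10 | benzhydrol from reduction of ketone 15 (carbinol carbon undefined; ring E cis) | CC(C)[Si](C(C)C)(C(C)C)OCc1c2c(cc(OCc3ccc(OC)cc3)c1C(O)c1cc(OC)cc(OC)c1)O[C@@H](c1ccc(OC)cc1)[C@H]2c1cc(OC)cc(OC)c1Br
F2 | step 10 | phenol sulfone: a5 hydroxyl free, a6 bearing CH(3,5-dimethoxyphenyl)(4-methylbenzenesulfonyl); ring E trans | CC(C)[Si](C(C)C)(C(C)C)OCc1c2c(cc(O)c1C(c1cc(OC)cc(OC)c1)S(=O)(=O)c1ccc(C)cc1)O[C@H](c1ccc(OC)cc1)[C@H]2c1cc(OC)cc(OC)c1Br
F3 | step 10 | (2S,3R,5S,6S) diastereomer of 19 (ring F of opposite configuration) | CC(C)[Si](C(C)C)(C(C)C)OCc1c2c(cc3c1[C@H](c1cc(OC)cc(OC)c1)[C@@H](c1ccc(OC)cc1)O3)O[C@H](c1ccc(OC)cc1)[C@H]2c1cc(OC)cc(OC)c1Br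
F4 | step 14 | thioacetate alcohol: S-acetylthiomethyl on d6, hydroxymethyl on a1 | OCc1c2c(cc3c1[C@@H](c1cc(OC)cc(OC)c1)[C@H](c1ccc(OC)cc1)O3)O[C@H](c1ccc(OC)cc1)[C@H]2c1cc(OC)cc(OC)c1CSC(C)=O
F5 | step 14 | thioacetate bromide: S-acetylthiomethyl on d6, bromomethyl on a1 | BrCc1c2c(cc3c1[C@@H](c1cc(OC)cc(OC)c1)[C@H](c1ccc(OC)cc1)O3)O[C@H](c1ccc(OC)cc1)[C@H]2c1cc(OC)cc(OC)c1CSC(C)=O
F6 | step 17 | Ca chloride from Markovnikov addition of HCl to 30 (Ca undefined) | ClC1Cc2c3c(cc4c2[C@@H](c2cc(OC)cc(OC)c2)[C@H](c2ccc(OC)cc2)O4)O[C@H](c2ccc(OC)cc2)[C@H]3c2cc(OC)cc(OC)c21
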